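Slowness in these two runs comes in two pieces: a late start, then a climb.

common to all: G 0.60 M
- Wednesday's: Q 1.6 mM; temperature 65 °C; run made earlier
- Tuesday's: Q 3.6 mM; temperature 98 °C; run made earlier
- delta: Q 2.4 mM; temperature 80 °C; time 2.5 h
- theta: Q 2.4 mM; temperature 50 °C; time 2.5 h
- alpha: Q 2.4 mM; temperature 110 °C; time 2.5 h
- Wednesday's (time / h: Z / %): 0.333: 4; 0.667: 4; 1.00: 8; 2.00: 14; 4.00: 40
- Tuesday's (time / min: Z / %): 4.00: 4; 8.00: 11; 12.0: 19; 25.0: 44; 50.0: 66

(each reading ± 2 percentage points)
* the flask with the highest amount of Z, in percent of the G charged ("all alike" if they lie within 1.5 percentage points) (delta / theta / alpha / all alike)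
* final Z, as a percentage of the G charged, in delta
* final Z, as a percentage of the G charged, in theta
* final Z, as a percentage of the G charged, in alpha
- a reading or a percentage of Z counts all its forms, free or not

Asked: what do you read from the runs?
Answer: I freeze the late climb as a pseudo-first-order constant k, the slope of −ln(1 − Z), where Z is the fraction of G charged. Wednesday's last two readings give 0.180 h⁻¹, and Tuesday's readings at 12.0 min and 25.0 min give 1.70 h⁻¹. Running those lines back to zero gives lags of 1.16 h and 0.0763 h.

Asked: and for a new flask?
Answer: I use the working clock, k times the time after the lag, and Z = 1 − exp(−clock). I take k proportional to c(Q). From Wednesday's run to Tuesday's, k per unit c(Q) rose by a factor 4.21 and the lag shrank by a factor 15.2; I spread both factors evenly over the degrees. Delta stands 0.455 of the way from Wednesday's temperature to Tuesday's, so k is 0.519 h⁻¹, the lag 0.337 h, the working clock 1.12, and Z 67.4 %.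

Asked: the weak spot?
Answer: The two runs moved c(Q) and temperature together, so the split between them is assumed. Alpha's 110 °C also lies above Tuesday's 98 °C. My reckoning there gives k of 1.91 h⁻¹ and Z 99.1 %. Theta's lag comes out at 4.01 h, longer than its 2.5 h, so I expect the level of Wednesday's readings inside its lag, 4 % to 8 %.

The forecast differs from my figures: alpha highest, delta 62 % (45 % to 75 %), theta 7 % (3 % to 15 %), alpha 82 % (50 % to 99 %), warning for alpha that “Z could stall well short”.

The flasks give alpha highest, with delta 62.7 %, theta 4.50 % and alpha 83.0 %.

    G + Q → D + Z (k = 0.0140 L mol⁻¹ min⁻¹, Ea = 81.0 kJ mol⁻¹)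
    G + D → Z + D, rate k2*[D]*[G] (k = 13.0 L mol⁻¹ min⁻¹, Ea = 49.0 kJ mol⁻¹)
    Q + Z → Q + J (k = 0.330 L mol⁻¹ min⁻¹, Ea = 69.0 kJ mol⁻¹)
    G + Z ⇌ X, settled at all times (K = 4.40 L mol⁻¹, ΔH = 28.0 kJ mol⁻¹)
    (constants at 80 °C)

The Z from delta's clock of 1.12 stood 4.8 percentage points above the Z of that flask. In theta at 2.50 h, G has a half-life of 19 h through the step with D, against 200 d through the step with Q, a rate ratio of 250. The half-life through the step with D is also longer than the 2.5 h of theta, and 93 % of the G is left there.

For the repeat of theta at 75 °C, the position between the temperatures of the two runs is 0.303, the clock 0.831, and Z 56.4 %. The computed flask gives 51.7 %.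

The readings come from a simulation for substances that don't exist, noise included.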